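Watch the split.

all flasks: gas phase 1.5 mM (held)

| run | substrate | catalyst | remark | time |
|---|---|---|---|---|
| summer | 0.020 M | 0.095 mM | run made earlier |  |
| spring | 0.020 M | 0.14 mM | run made earlier |  |
| noon | 0.010 M | 0.19 mM | run made earlier |  |
| flask | 0.020 M | 0.19 mM |  | 40 min |

| run | time / min | target / % | substrate / % |
|---|---|---|---|
| summer | 8.00 | 1.7 | 90.8 |
| summer | 15.0 | 4.6 | 80.5 |
| summer | 25.0 | 6.1 | 68.5 |
| summer | 30.0 | 9.5 | 64.0 |
| summer | 40.0 | 11.2 | 52.0 |
| summer | 50.0 | 12.1 | 43.2 |
| spring | 3.00 | 2.6 | 96.6 |
| spring | 10.0 | 3.5 | 86.5 |
| spring | 15.0 | 5.6 | 78.8 |
| spring | 25.0 | 10.8 | 65.2 |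
| spring | 40.0 | 13.2 | 50.4 |
| spring | 50.0 | 17.4 | 41.5 |
| noon | 4.00 | 2.8 | 95.7 |
| noon | 8.00 | 3.4 | 85.3 |
| noon | 15.0 | 9.0 | 72.6 |
| noon | 25.0 | 13.7 | 57.3 |
| noon | 50.0 | 24.2 | 29.4 |

(each reading ± 1 percentage point)

- the target standing at 40 min, as a percentage of the substrate charged
- the change that raises the amount of target at 40 min, in percent of the substrate charged most ("none" if none brings more than 2 percentage points) (north-east / south-west / west / none)
- amount of target at 40 min, in percent of the substrate charged, after north-east

- north-east: doubling the amount of catalyst, all else as stated
- south-west: doubling the transfer coefficient of the gas phase, all else as stated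
- west: doubling the saturation concentration of gas phase, all else as stated

- the numbers in the tables scatter with a standard deviation of 1 percentage point
- at the start none of the gas phase is in solution

From each run's last reading we divide the target by the substrate lost otherwise, then by the catalyst charged. This gives 2.85 /mM for summer, 3.02 /mM for spring and 2.75 /mM for noon, although noon holds twice summer's catalyst and half its substrate. We carry the mean, 2.87 /mM, as g, the split constant: a selectivity factor per unit of catalyst. With catalyst C, target's share of the lost substrate is gC/(1+gC), so the flask's share is 35.3%.

Next comes the loss. At 40.0 min summer had lost 48.0% and spring 49.6%, and spring's loss, kept flat, puts the flask at 17.5%. That flat loss is our weak link. Spring lost more than summer by 1.6 percentage points at 40.0 min and 1.7 points at 50.0 min, steps near the scatter but alike. Carried in proportion to catalyst, they give an extra loss, as a fraction of the charge, of 0.367 /mM, so by our reckoning the flask loses 51.4% and we commit to 18.2%. Doubled catalyst then gives 30.5%. Doubled saturation, read as a doubled clock with the remaining substrate squared, gives 27.0%, which is less. We rank doubled transfer lower, without a number.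

The forecast says 17.5%, and 29% after north-east: “North-east narrowly wins.” The flask gives 18.6%, and north-east gives 31.6%, a gain of 13 points against 10 points for west and 3.7 points for south-west.

    gas phase ⇌ dissolved gas, rate k1*(csat - [dissolved gas]) (kL = 0.490 /min)
    substrate + dissolved gas + catalyst → catalyst + target (k = 43000 /M²/min)
    dissolved gas → decomposed reagent (k = 0.0620 /min)
    substrate + dissolved gas → uncatalysed product (k = 15.0 /M/min)

In these equations g stands for the catalysed constant over the uncatalysed one. Target stays low in the flask partly through the step to uncatalysed product together with the early reading: without that step the flask gives 28.4%, and at 400 min it gives 35.3%. Applied to the 52.8% of substrate the flask has lost, g gives 18.6% target, against the flask's 18.6%. The neighbour with a quarter of the catalyst leaves 54.9% substrate, and g applied to what it lost gives 5.46% target, against its 5.45%.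

The data are calculated with constants of no real substance; scatter was added.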